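The constants used here are assumed, and the outcome is calculated.

Start from the late end of the run: target forms by one step that needs reagent, so the last target forms with the last reagent, and what you want beforehand is how much target a charge of reagent can buy.

the same everywhere: starting material 0.050 M; reagent 1.10 equiv; second substrate 0.200 equiv; protic impurity 2.50 mM; time 1.0 min

|  | temperature |
|---|---|
| south-west | 25 °C |
| north-east | 40 °C |
| west | 10 °C |

    starting material + reagent → target (k1 = 0.905 L mol⁻¹ s⁻¹, Ea1 = 57.0 kJ mol⁻¹)
    second substrate + reagent → second product (k2 = 0.121 L mol⁻¹ s⁻¹, Ea2 = 40.0 kJ mol⁻¹)
    2 reagent → self-condensation product (k3 = 0.820 L mol⁻¹ s⁻¹, Ea3 = 43.0 kJ mol⁻¹)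
    second substrate + protic impurity → quenched substrate (k4 = 128 L mol⁻¹ s⁻¹, Ea4 = 36.0 kJ mol⁻¹)
    (constants at 25 °C)

- two of one species on the left: rate k times its square, two consumed each time
- at 25 °C the constants are as listed, elsewhere as the activation energies make them

- the flask that comes out highest in amount of target, in percent of the starting material charged, or "all alike" when all lie within 1.5 percentage points (south-west / north-east / west / all alike)
- target at the end, in percent of the starting material charged, south-west
- target at the end, in percent of the starting material charged, north-east
- target at the end, in percent of the starting material charged, west

First question, by my own reckoning: who takes the reagent? Write A for starting material and B for reagent. B goes to self-condensation against target in the ratio ρ[B]/[A], where ρ, a selectivity factor, is 2 times the self-condensation constant divided by the main-step constant; in south-west ρ is 1.81. I set the second substrate aside, since at the start of south-west its step runs at 0.0267 of the main step. Dividing the two rates removes time, and for b equivalents of B the integral gives the ceiling, the share of starting material turned to target when B reaches zero: C = 1 − [1 + (ρ − 1)b]^(−1/(ρ − 1)). For south-west the ceiling is 54.4%. Warming lowers ρ, because the main step has the higher activation energy: ρ is 1.38 in north-east and 2.44 in west, so their ceilings are 60.1% and 48.2%.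

Second question: does the minute reach the ceiling? B falls at least as fast as a pseudo-first-order decay on the A left at the ceiling, with time constant 0.307 min in north-east, which is shorter than the minute. So, by this reckoning with the second substrate set aside, north-east holds at most 4.22% of unused reagent, counted against the starting material charged, and stands at 55.9% or better, which is above the ceilings of south-west and west. I commit to north-east, between those two figures.

The forecast also says north-east, with 48.5% (45% to 52%) for south-west, 58.5% (54% to 63%) for north-east and 31.5% (28% to 35%) for west, on the ground that self-condensation “strips the reagent well before the starting material is used up”.

The flasks give 48.6% in south-west, 58.8% in north-east and 31.8% in west, so north-east comes out highest. Left for 10.0 min, south-west reaches 53.7%, against its ceiling of 54.4%. A south-west flask with 0.660 equiv of reagent has, by the same ρ, a ceiling of 41.1%; it stood at 36.9% after 1.00 min, with 5.8% of its reagent charge still there.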